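The route rests on the C15–C5' bond. The threo pair C15(OH)/C5'(O-lactone), lying between the preformed butenolide ring and the C13 branch, is read as the adduct of a (13E)-C15 enal and C5 of 4-methyl-2-silyloxyfuran. One titanium–BINOL vinylogous Mukaiyama aldol joins the fragments, sets both centres and unveils the butenolide, closing no ring. The enal is larixol (rings A and B intact) after O6-relayed oxidation of C18, masking as the O6–C18 oxolane acetal, hydration at C8 and two-carbon extension at C13. The new 15-OH then steers a singlet-oxygen ene shift of C13=C14 to the 14-hydroxy C13=C16 methylene.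

Key step: step 14

Remark on numbering: labdane numbering is used; the butenolide atoms are primed (O1', C2' carbonyl, C3', C4' bearing the methyl, C5' the ring CH–O).
Remark on geometry: 6α-OH and the 4α-methyl (C18) are both equatorial and peri across C5, so O6 and C18 lie at 1,5-hydrogen-transfer distance and can be bridged by one bond. The target is taken, as formulated, as the open 6-hydroxy-18-aldehyde, with its lactol as a tautomer.
Remark on the catalyst: Si-face attack at C15 is assumed to require (S)-BINOL, by analogy with other titanium–BINOL aldehyde additions; the antipode is to be confirmed on 3-methylbut-2-enal before material is committed.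

Step 1
Reactants: 1 larixol, labda-8(17),14-diene-6α,13(S)-diol
Product: 2 6α-hydroxy-14,15-dinorlabd-8(17)-en-13-one
Conditions: KMnO4, acetone, 0 °C → rt
Reagents that add atoms: none
Why: Permanganate degradation of the tertiary vinyl carbinol (oxidative cleavage, then oxidative decarboxylation of the α-hydroxy acid) should stop at the C13 methyl ketone, as it does with manool-type diterpenes, because the monosubstituted vinyl group reacts faster than the hindered exocyclic alkene and the secondary 6-OH.

Step 2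
Reactants: 2 6α-hydroxy-14,15-dinorlabd-8(17)-en-13-one
Product: 3 6α-nitrite ester of 2
Conditions: NOCl, pyridine, −30 °C, dark
Reagents that add atoms: nitrosyl chloride, ClN=O
Why: O-Nitrosation of the only hydroxyl is fast in cold pyridine, where the buffered medium should keep electrophilic addition of NOCl to the 8(17)-alkene slow (nitrite ester formation).

Step 3
Reactants: 3 6α-nitrite ester of 2
Product: 5 6α-hydroxy-13-oxo-14,15-dinorlabd-8(17)-en-18-al oxime, via C18-nitroso alcohol 4 (not isolated)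
Conditions: hν (Hg lamp, Pyrex), benzene, 10 °C, N2; then iPrOH, reflux
Reagents that add atoms: none
Why: Barton nitrite photolysis: O–NO homolysis gives the 6α-alkoxy radical, whose equatorial oxygen is peri to the equatorial 4α-methyl, so 1,5-hydrogen transfer through a six-membered transition state should reach only C18 (the axial 4β-methyl and C20 lie on the far face); NO recombines at C18 and the nitroso compound tautomerises to the oxime on warming, fixing C4 with the oxidised carbon α, while the cool nonpolar medium is chosen to hold back β-scission toward the C7 allyl radical.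

Step 4
Reactants: 5 6α-hydroxy-13-oxo-14,15-dinorlabd-8(17)-en-18-al oxime
Product: 6 6α-hydroxy-13-oxo-14,15-dinorlabd-8(17)-en-18-al
Conditions: NaNO2, AcOH/H2O, 10 °C
Reagents that add atoms: water, O
Why: Nitrosative deoximation, the classical follow-up to a Barton oxime, should release the neopentyl aldehyde under mild acid; C4 is quaternary and cannot epimerise.

Step 5
Reactants: 6 6α-hydroxy-13-oxo-14,15-dinorlabd-8(17)-en-18-al
Product: 7 6α,18-epoxy-18-methoxy-14,15-dinorlabd-8(17)-en-13-one (both C18 anomers, either serves)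
Conditions: PPTS (cat.), MeOH, rt; chromatography on SiO2
Reagents that add atoms: methanol, CO
Why: Acid-catalysed acetalisation: the peri 6α-hydroxyl captures the C18 oxocarbenium ion intramolecularly, so the cyclic methyl acetal should win over the dimethyl acetal; PPTS is too weak to move the exocyclic alkene, and any C13 dimethyl ketal reverts on silica.

Step 6
Reactants: 7 6α,18-epoxy-18-methoxy-14,15-dinorlabd-8(17)-en-13-one
Product: 8 6α,18:8α,17-diepoxy-18-methoxy-14,15-dinorlabdan-13-one
Conditions: mCPBA, NaHCO3, CH2Cl2, 0 °C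
Reagents that add atoms: mCPBA, OOC(=O)c1cccc(Cl)c1
Why: Prilezhaev epoxidation should occur from the α face because the β face of C8 is screened by the axial C20 methyl, which sets C8 with oxygen α; bicarbonate protects the acetal and the cold medium avoids Baeyer–Villiger reaction of the ketone.

Step 7
Reactants: 8 6α,18:8α,17-diepoxy-18-methoxy-14,15-dinorlabdan-13-one
Product: 9 6α,18-epoxy-18-methoxy-14,15-dinorlabdane-8α,13-diol (C13 epimers)
Conditions: LiAlH4, THF, 0 °C → rt
Reagents that add atoms: none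
Why: Hydride opens the spiro-epoxide by SN2 attack at the primary C17, so the C8–O bond is untouched (8α-OH, 8β-methyl); the ketone is reduced as well and the acetal is inert.

Step 8
Reactants: 9 6α,18-epoxy-18-methoxy-14,15-dinorlabdane-8α,13-diol
Product: 10 6α,18-epoxy-8α-hydroxy-18-methoxy-14,15-dinorlabdan-13-one
Conditions: nPr4N[RuO4] (5 mol %), NMO, 4 Å molecular sieves, CH2Cl2, rt
Reagents that add atoms: none
Why: Ley–Griffith oxidation converts only the secondary C13 carbinol (both epimers converge) under neutral conditions that spare the acetal; the tertiary 8-OH cannot be oxidised.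

Step 9
Reactants: 10 6α,18-epoxy-8α-hydroxy-18-methoxy-14,15-dinorlabdan-13-one
Product: 11 6α,18-epoxy-18-methoxy-8α-(trimethylsilyloxy)-14,15-dinorlabdan-13-one
Conditions: N-(trimethylsilyl)imidazole, CH2Cl2, rt
Reagents that add atoms: N-(trimethylsilyl)imidazole, C[Si](C)(C)n1ccnc1
Why: This neutral, powerful silyl donor should cap the hindered tertiary alcohol without forming a silyl enol ether from the methyl ketone (O-silylation); the cap prevents O8 from closing onto C13 as hemiketal or, later, by oxa-Michael addition.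

Step 10
Reactants: 11 6α,18-epoxy-18-methoxy-8α-(trimethylsilyloxy)-14,15-dinorlabdan-13-one; 12 triethyl phosphonoacetate
Product: 13 ethyl (13E)-6α,18-epoxy-18-methoxy-8α-(trimethylsilyloxy)labd-13-en-15-oate
Conditions: NaH, THF, 0 → 50 °C; minor (13Z) isomer removed by chromatography
Reagents that add atoms: triethyl phosphonoacetate (compound 12), CCOC(=O)CP(=O)(OCC)OCC
Why: Horner–Wadsworth–Emmons olefination of the methyl ketone should favour the E enoate, in which the ester is trans to the larger C12 chain and therefore cis to the C16 methyl.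

Step 11
Reactants: 13 ethyl (13E)-6α,18-epoxy-18-methoxy-8α-(trimethylsilyloxy)labd-13-en-15-oate
Product: 14 (13E)-6α,18-epoxy-18-methoxy-8α-(trimethylsilyloxy)labd-13-en-15-ol
Conditions: iBu2AlH, CH2Cl2, −78 °C; aq. KNaC4H4O6 (Rochelle salt)
Reagents that add atoms: none
Why: 1,2-Reduction of the enoate to the allylic alcohol by the aluminium hydride leaves the silyl ether, the acetal and the alkene geometry untouched.

Step 12
Reactants: 14 (13E)-6α,18-epoxy-18-methoxy-8α-(trimethylsilyloxy)labd-13-en-15-ol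
Product: 15 (13E)-6α,18-epoxy-18-methoxy-8α-(trimethylsilyloxy)labd-13-en-15-al
Conditions: MnO2, CH2Cl2, rt
Reagents that add atoms: none
Why: Heterogeneous, neutral allylic oxidation should stop at the enal without E/Z isomerisation or loss of the silyl ether.

Step 13
Reactants: 16 4-methylfuran-2(5H)-one
Product: 17 4-methyl-2-(trimethylsilyloxy)furan
Conditions: TMSOTf, Et3N, Et2O, 0 °C; distillation
Reagents that add atoms: trimethylsilyl triflate, C[Si](C)(C)OS(=O)(=O)C(F)(F)F
Why: Soft enolisation: O-silylation of the lactone carbonyl and removal of a C5 proton by the amine give the aromatic silyloxyfuran; the trimethylsilyl group is chosen because it transfers readily in the catalytic aldol and leaves the adduct under mild acid.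

Step 14
Reactants: 15 (13E)-6α,18-epoxy-18-methoxy-8α-(trimethylsilyloxy)labd-13-en-15-al; 17 4-methyl-2-(trimethylsilyloxy)furan
Product: 19 (13E,15R)-6α,18-epoxy-18-methoxy-15-[(5R)-4-methyl-2-oxo-2,5-dihydrofuran-5-yl]labd-13-ene-8α,15-diol, via bis(trimethylsilyl) aldol adduct 18 (not isolated)
Conditions: Ti(OiPr)4 (20 mol %), (S)-BINOL (20 mol %), Et2O, −20 °C; then PPTS, MeOH, rt
Reagents that add atoms: 4-methyl-2-(trimethylsilyloxy)furan (compound 17), CC1=COC(O[Si](C)(C)C)=C1
Why: The BINOL–titanium Lewis acid binds the aldehyde oxygen of 15 and C5 of silyloxyfuran 17 adds to C15 through an open transition state; silyl transfer to the aldolate releases the catalyst and leaves the 4-methylbutenolide (vinylogous Mukaiyama aldol). The closest known reaction is the titanium–BINOL-catalysed addition of 2-trimethylsilyloxyfuran to aldehydes, applied here to a β,β-disubstituted enal. No ring is closed, because the lactone ring arrives as the furan. C15 is set by the catalyst alone (Si face; the nearest substrate stereocentre, C9, is five bonds away), and C5' follows from the threo preference of the Lewis-acid open transition state, in which the furan ring oxygen and the alkenyl residue avoid each other. The step needs 1,2- over 1,4-addition and γ- over α-attack: the first is secured by the fully substituted C13, the second is inherent to 2-silyloxyfurans, and the acetal and silyl ether offer no competing electrophile to this mild Lewis acid. Methanolic PPTS then removes both trimethylsilyl groups without base, so the epimerisable C5' is untouched and the methyl acetal merely exchanges with the solvent; the 8-OH cap is no longer needed once the enal is consumed.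

Step 15
Reactants: 19 (13E,15R)-6α,18-epoxy-18-methoxy-15-[(5R)-4-methyl-2-oxo-2,5-dihydrofuran-5-yl]labd-13-ene-8α,15-diol
Product: 21 (14S,15R)-6α,18-epoxy-18-methoxy-15-[(5R)-4-methyl-2-oxo-2,5-dihydrofuran-5-yl]labd-13(16)-ene-8α,14,15-triol, via 14-hydroperoxide 20 (not isolated)
Conditions: O2, tetraphenylporphyrin (cat.), visible light, CCl4, −10 °C; then PPh3, 0 °C
Reagents that add atoms: oxygen, O=O
Why: Hydroxyl-directed Schenck ene reaction: with H15 eclipsing the alkene to avoid A(1,3) strain against the cis C16 methyl, the 15-OH should hydrogen-bond the incoming singlet oxygen on one face, so oxygen adds to C14 threo to C15 (14S) and a hydrogen is taken from the cis C16 methyl to leave the C13=C16 methylene; the electron-poor butenolide alkene is inert and PPh3 reduces the hydroperoxide in the same flask without base.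

Step 16
Reactants: 21 (14S,15R)-6α,18-epoxy-18-methoxy-15-[(5R)-4-methyl-2-oxo-2,5-dihydrofuran-5-yl]labd-13(16)-ene-8α,14,15-triol
Product: 23 target CNP0156243.1, (14S,15R)-6α,8α,14,15-tetrahydroxy-15-[(5R)-4-methyl-2-oxo-2,5-dihydrofuran-5-yl]labd-13(16)-en-18-al, via 6α,18-lactol 22 (not isolated)
Conditions: 1 M aq. HCl, THF, 0 °C → rt
Reagents that add atoms: water, O
Why: Acid-catalysed hydrolysis of the mixed cyclic acetal through the oxocarbenium ion gives the lactol, which opens to the 6α-hydroxy-18-aldehyde; no stereocentre is at risk (C4 is quaternary, C5' is labile to base but not to acid) and dilute acid at room temperature should leave the tertiary 8-OH and the allylic diol intact.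

Compound list
1 | larixol, labda-8(17),14-diene-6α,13(S)-diol | C=C[C@@](C)(O)CC[C@@H]1[C@@]2(C)CCCC(C)(C)[C@@H]2[C@@H](O)CC1=C | starting material
2 | 6α-hydroxy-14,15-dinorlabd-8(17)-en-13-one | CC(=O)CC[C@@H]1[C@@]2(C)CCCC(C)(C)[C@@H]2[C@@H](O)CC1=C | intermediate
3 | 6α-nitrite ester of 2 | CC(=O)CC[C@@H]1[C@@]2(C)CCCC(C)(C)[C@@H]2[C@@H](ON=O)CC1=C | intermediate
4 | 6α-hydroxy-18-nitroso-14,15-dinorlabd-8(17)-en-13-one | CC(=O)CC[C@@H]1[C@@]2(C)CCC[C@@](C)(CN=O)[C@@H]2[C@@H](O)CC1=C | intermediate (not isolated)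
5 | 6α-hydroxy-13-oxo-14,15-dinorlabd-8(17)-en-18-al oxime | CC(=O)CC[C@@H]1[C@@]2(C)CCC[C@@](C)(C=NO)[C@@H]2[C@@H](O)CC1=C | intermediate
6 | 6α-hydroxy-13-oxo-14,15-dinorlabd-8(17)-en-18-al | CC(=O)CC[C@@H]1[C@@]2(C)CCC[C@@](C)(C=O)[C@@H]2[C@@H](O)CC1=C | intermediate
7 | 6α,18-epoxy-18-methoxy-14,15-dinorlabd-8(17)-en-13-one (C18 anomers) | CC(=O)CC[C@@H]1[C@@]2(C)CCC[C@@](C)(C3OC)[C@@H]2[C@@H](O3)CC1=C | intermediate
8 | 6α,18:8α,17-diepoxy-18-methoxy-14,15-dinorlabdan-13-one | CC(=O)CC[C@@H]1[C@@]2(C)CCC[C@@](C)(C3OC)[C@@H]2[C@@H](O3)C[C@]14CO4 | intermediate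
9 | 6α,18-epoxy-18-methoxy-14,15-dinorlabdane-8α,13-diol (C13 epimers) | CC(O)CC[C@@H]1[C@@]2(C)CCC[C@@](C)(C3OC)[C@@H]2[C@@H](O3)C[C@@]1(C)O | intermediate
10 | 6α,18-epoxy-8α-hydroxy-18-methoxy-14,15-dinorlabdan-13-one | CC(=O)CC[C@@H]1[C@@]2(C)CCC[C@@](C)(C3OC)[C@@H]2[C@@H](O3)C[C@@]1(C)O | intermediate
11 | 6α,18-epoxy-18-methoxy-8α-(trimethylsilyloxy)-14,15-dinorlabdan-13-one | CC(=O)CC[C@@H]1[C@@]2(C)CCC[C@@](C)(C3OC)[C@@H]2[C@@H](O3)C[C@@]1(C)O[Si](C)(C)C | intermediate
12 | triethyl phosphonoacetate | CCOC(=O)CP(=O)(OCC)OCC | starting material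
13 | ethyl (13E)-6α,18-epoxy-18-methoxy-8α-(trimethylsilyloxy)labd-13-en-15-oate | CCOC(=O)/C=C(\C)CC[C@@H]1[C@@]2(C)CCC[C@@](C)(C3OC)[C@@H]2[C@@H](O3)C[C@@]1(C)O[Si](C)(C)C | intermediate
14 | (13E)-6α,18-epoxy-18-methoxy-8α-(trimethylsilyloxy)labd-13-en-15-ol | OC/C=C(\C)CC[C@@H]1[C@@]2(C)CCC[C@@](C)(C3OC)[C@@H]2[C@@H](O3)C[C@@]1(C)O[Si](C)(C)C | intermediate
15 | (13E)-6α,18-epoxy-18-methoxy-8α-(trimethylsilyloxy)labd-13-en-15-al | O=C/C=C(\C)CC[C@@H]1[C@@]2(C)CCC[C@@](C)(C3OC)[C@@H]2[C@@H](O3)C[C@@]1(C)O[Si](C)(C)C | intermediate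
16 | 4-methylfuran-2(5H)-one | CC1=CC(=O)OC1 | starting material
17 | 4-methyl-2-(trimethylsilyloxy)furan | CC1=COC(O[Si](C)(C)C)=C1 | intermediate
18 | 8,15-bis(trimethylsilyl) ether of 19 | C/C(CC[C@@H]1[C@@]2(C)CCC[C@@](C)(C3OC)[C@@H]2[C@@H](O3)C[C@@]1(C)O[Si](C)(C)C)=C\[C@@H](O[Si](C)(C)C)[C@@H]1OC(=O)C=C1C | intermediate (not isolated)
19 | (13E,15R)-6α,18-epoxy-18-methoxy-15-[(5R)-4-methyl-2-oxo-2,5-dihydrofuran-5-yl]labd-13-ene-8α,15-diol | C/C(CC[C@@H]1[C@@]2(C)CCC[C@@](C)(C3OC)[C@@H]2[C@@H](O3)C[C@@]1(C)O)=C\[C@@H](O)[C@@H]1OC(=O)C=C1C | intermediate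
20 | (14S,15S)-6α,18-epoxy-14-hydroperoxy-18-methoxy-15-[(5R)-4-methyl-2-oxo-2,5-dihydrofuran-5-yl]labd-13(16)-ene-8α,15-diol | C=C(CC[C@@H]1[C@@]2(C)CCC[C@@](C)(C3OC)[C@@H]2[C@@H](O3)C[C@@]1(C)O)[C@H](OO)[C@@H](O)[C@@H]1OC(=O)C=C1C | intermediate (not isolated)
21 | (14S,15R)-6α,18-epoxy-18-methoxy-15-[(5R)-4-methyl-2-oxo-2,5-dihydrofuran-5-yl]labd-13(16)-ene-8α,14,15-triol | C=C(CC[C@@H]1[C@@]2(C)CCC[C@@](C)(C3OC)[C@@H]2[C@@H](O3)C[C@@]1(C)O)[C@H](O)[C@@H](O)[C@@H]1OC(=O)C=C1C | intermediate
22 | 6α,18-lactol tautomer of the target (6α,18-epoxy-18-hydroxy) | C=C(CC[C@@H]1[C@@]2(C)CCC[C@@](C)(C3O)[C@@H]2[C@@H](O3)C[C@@]1(C)O)[C@H](O)[C@@H](O)[C@@H]1OC(=O)C=C1C | intermediate (not isolated)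
23 | CNP0156243.1, (14S,15R)-6α,8α,14,15-tetrahydroxy-15-[(5R)-4-methyl-2-oxo-2,5-dihydrofuran-5-yl]labd-13(16)-en-18-al | C=C(CC[C@@H]1[C@@]2(C)CCC[C@@](C)(C=O)[C@@H]2[C@@H](O)C[C@@]1(C)O)[C@H](O)[C@@H](O)[C@@H]1OC(=O)C=C1C | target

Total step count: 16. Longest linear sequence: 15 steps (1 to 23 through steps 1–12 and 14–16); step 13 is the one-step side branch.

Steps most likely to fail

Step 3 (radical relay). The 6-alkoxy radical is homoallylic to C8=C17, so β-scission of ring B toward an allyl radical, or addition of NOCl to the alkene in step 2, may outrun hydrogen transfer to C18. The fallback removes the alkene before the relay instead of changing the photolysis. It sets out from 2: buffered mCPBA should give 6α-hydroxy-8α,17-epoxy-14,15-dinorlabdan-13-one F1, since the homoallylic hydroxyl and the C20 methyl both send the peracid to the α face. NOCl in pyridine gives its 6-nitrite F2, and photolysis proceeds through the C18-nitroso epoxy alcohol F3 to the epoxy oxime F4. Buffered aqueous TiCl3/NH4OAc cleaves the oxime to the epoxy hydroxy-aldehyde F5, and PPTS in methanol at 0 °C closes the acetal, so the route is rejoined at 8. Without the alkene, 1,5-hydrogen transfer is the only low-barrier path open to the alkoxy radical.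

Step 14 (key aldol). Weak facial discrimination at C15, a poor threo:erythro ratio or slow turnover may result because the enal is hindered and β,β-disubstituted. The fallback replaces catalyst control by an auxiliary-controlled syn-glycolate aldol followed by butenolide annulation. It sets out from 15: the dibutylboron enolate of (S)-4-benzyl-3-[2-(4-methoxybenzyloxy)acetyl]oxazolidin-2-one (Bu2BOTf, Et3N, CH2Cl2, −78 °C) should give the Evans syn adduct, the 15-hydroxy-5'-(4-methoxybenzyloxy) imide F6, with the same spatial arrangement at C15 and C5' as in 19. AlMe3/MeONHMe·HCl converts it into the Weinreb amide F7, and TESCl/imidazole gives the 15-O-triethylsilyl amide F8. MeMgBr gives the methyl ketone F9, whose carbonyl carbon becomes C4'. Buffered DDQ frees the 5'-hydroxyl to give the α-hydroxy ketone F10. Ph3P=C=C=O in warm toluene acylates O5' and closes the ring by intramolecular Wittig reaction to the silylated butenolide F11. PPTS in methanol removes both silyl ethers and the route is rejoined at 19.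

Step 15 (directed ene). Hydroxyl direction may be lost, because the lactone oxygen competes as hydrogen-bond acceptor, giving the erythro hydroperoxide; hydrogen may also be taken from C12 instead of C16. The fallback separates the two events into epoxidation and isomerisation. It sets out from 19: mCPBA (NaHCO3, CH2Cl2, 0 °C) should epoxidise the electron-rich C13=C14 bond threo to the 15-OH under the same A(1,3) control, giving the threo-13,14-epoxy-15-ol F12. Cp2TiCl (from Cp2TiCl2 and Mn powder, THF) then opens the C13–O bond homolytically to the tertiary C13 radical; this loses a hydrogen atom from C16 to a second trivalent titanium species. The 14-OH is formed with retention and the C13=C16 methylene appears, so the route is rejoined at 21.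

Further compounds
F1 | step 3 | 6α-hydroxy-8α,17-epoxy-14,15-dinorlabdan-13-one | CC(=O)CC[C@@H]1[C@@]2(C)CCCC(C)(C)[C@@H]2[C@@H](O)C[C@]14CO4
F2 | step 3 | 6α-nitrite ester of F1 | CC(=O)CC[C@@H]1[C@@]2(C)CCCC(C)(C)[C@@H]2[C@@H](ON=O)C[C@]14CO4
F3 | step 3 | 8α,17-epoxy-6α-hydroxy-18-nitroso-14,15-dinorlabdan-13-one | CC(=O)CC[C@@H]1[C@@]2(C)CCC[C@@](C)(CN=O)[C@@H]2[C@@H](O)C[C@]14CO4
F4 | step 3 | 8α,17-epoxy-6α-hydroxy-13-oxo-14,15-dinorlabdan-18-al oxime | CC(=O)CC[C@@H]1[C@@]2(C)CCC[C@@](C)(C=NO)[C@@H]2[C@@H](O)C[C@]14CO4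
F5 | step 3 | 8α,17-epoxy-6α-hydroxy-13-oxo-14,15-dinorlabdan-18-al | CC(=O)CC[C@@H]1[C@@]2(C)CCC[C@@](C)(C=O)[C@@H]2[C@@H](O)C[C@]14CO4
F6 | step 14 | Evans syn-glycolate aldol imide (15-hydroxy, 5'-O-PMB, 8-O-TMS, (S)-4-benzyloxazolidinone) | C/C(CC[C@@H]1[C@@]2(C)CCC[C@@](C)(C3OC)[C@@H]2[C@@H](O3)C[C@@]1(C)O[Si](C)(C)C)=C\[C@@H](O)[C@H](OCc1ccc(OC)cc1)C(=O)N1[C@@H](Cc2ccccc2)COC1=O
F7 | step 14 | Weinreb amide from F6 | C/C(CC[C@@H]1[C@@]2(C)CCC[C@@](C)(C3OC)[C@@H]2[C@@H](O3)C[C@@]1(C)O[Si](C)(C)C)=C\[C@@H](O)[C@H](OCc1ccc(OC)cc1)C(=O)N(C)OC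
F8 | step 14 | 15-O-triethylsilyl ether of F7 | C/C(CC[C@@H]1[C@@]2(C)CCC[C@@](C)(C3OC)[C@@H]2[C@@H](O3)C[C@@]1(C)O[Si](C)(C)C)=C\[C@@H](O[Si](CC)(CC)CC)[C@H](OCc1ccc(OC)cc1)C(=O)N(C)OC
F9 | step 14 | methyl ketone from F8 (5'-O-PMB, carbonyl carbon = C4') | C/C(CC[C@@H]1[C@@]2(C)CCC[C@@](C)(C3OC)[C@@H]2[C@@H](O3)C[C@@]1(C)O[Si](C)(C)C)=C\[C@@H](O[Si](CC)(CC)CC)[C@H](OCc1ccc(OC)cc1)C(C)=O
F10 | step 14 | α-hydroxy methyl ketone from F9 | C/C(CC[C@@H]1[C@@]2(C)CCC[C@@](C)(C3OC)[C@@H]2[C@@H](O3)C[C@@]1(C)O[Si](C)(C)C)=C\[C@@H](O[Si](CC)(CC)CC)[C@H](O)C(C)=O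
F11 | step 14 | 15-O-triethylsilyl 8-O-trimethylsilyl ether of 19 | C/C(CC[C@@H]1[C@@]2(C)CCC[C@@](C)(C3OC)[C@@H]2[C@@H](O3)C[C@@]1(C)O[Si](C)(C)C)=C\[C@@H](O[Si](CC)(CC)CC)[C@@H]1OC(=O)C=C1C
F12 | step 15 | threo-13,14-epoxide of 19 (oxirane oxygen on the face of the 15-OH) | C[C@]1(CC[C@@H]2[C@@]3(C)CCC[C@@](C)(C4OC)[C@@H]3[C@@H](O4)C[C@@]2(C)O)O[C@@H]1[C@@H](O)[C@@H]1OC(=O)C=C1C
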